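**Retrosyn­thetic overview**
- The target is two hexasubstituted acylphloroglucinol rings joined by one CH2. The last step removes five methoxymethyl (MOM) ethers.
- Key disconnection: the bond between ring A C5 (the carbon flanked by the C4 and C6 hydroxyl-bearing carbons of the ring with three free OH) and the bridge CH2. Both rings are complete, so ring A enters as an aryl bromide and ring B as a benzylzinc chloride (Negishi sp2–sp3 coupling).
- Ring A half: 2,4,6-trihydroxytoluene is C-butanoylated, tris-MOM protected and brominated at its last free carbon.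
- Ring B half: the same triol is formylated first. The hydroxyl para to CHO is then methylated, which places OMe para to the future bridge carbon. Butanoylation of the last free carbon, bis-MOM protection and CHO → CH2OH → CH2Cl → CH2ZnCl follow.
- No ring is formed in the route; both benzene rings come from the purchased triol.

Key step: step 11

Assumption: the three starting materials and all reagents are purchasable, and the target has no stereocentre, so no stereocontrol is needed.

**Route**

Step 1
Reactants: 1 2,4,6-trihydroxytoluene; 2 butanoyl chloride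
Product: 3 1-(2,4,6-trihydroxy-3-methylphenyl)butan-1-one
Conditions: AlCl3 (3.5 equiv), CH2Cl2–MeNO2, 0 °C → rt; aq. HCl
Reagents that add atoms: butanoyl chloride, CCCC(Cl)=O
Why: Friedel–Crafts C-acylation of the strongly activated ring at one of its two equivalent free positions; the AlCl3-complexed ketone deactivates the ring against a second acylation.

Step 2
Reactants: 3 1-(2,4,6-trihydroxy-3-methylphenyl)butan-1-one; 4 chloromethyl methyl ether
Product: 5 1-[2,4,6-tris(methoxymethoxy)-3-methylphenyl]butan-1-one
Conditions: NaH (4 equiv), MOMCl (4 equiv), DMF, 0 °C → rt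
Reagents that add atoms: chloromethyl methyl ether, COCCl
Why: Williamson-type O-alkylation of the sodium phenoxides by the hard, very reactive chloromethyl ether; NaH in DMF breaks the O–H···O=C chelates, so both ortho hydroxyls should be etherified as well.

Step 3
Reactants: 5 1-[2,4,6-tris(methoxymethoxy)-3-methylphenyl]butan-1-one
Product: 6 1-[3-bromo-2,4,6-tris(methoxymethoxy)-5-methylphenyl]butan-1-one
Conditions: NBS (1.05 equiv), MeCN, 0 °C → rt, dark
Reagents that add atoms: N-bromosuccinimide, O=C1CCC(=O)N1Br
Why: electrophilic aromatic bromination at the only free ring carbon, activated by two ortho and one para alkoxy group; the neutral conditions spare the MOM acetals and the ketone α-position.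

Step 4
Reactants: 1 2,4,6-trihydroxytoluene
Product: 8 2,4,6-trihydroxy-3-methylbenzaldehyde, via aryliminium chloride 7 (not isolated)
Conditions: POCl3 (1.1 equiv), DMF (1.2 equiv), EtOAc, 0 °C → rt; then H2O, 60 °C
Reagents that add atoms: N,N-dimethylformamide, CN(C)C=O; water, O; phosphoryl chloride, O=P(Cl)(Cl)Cl (chloride counter-ion of 7 only)
Why: Vilsmeier–Haack formylation; the chloroiminium ion attacks one of the two equivalent free positions, and the resulting iminium salt deactivates the ring against a second attack until it is hydrolysed.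

Step 5
Reactants: 8 2,4,6-trihydroxy-3-methylbenzaldehyde
Product: 9 2,6-dihydroxy-4-methoxy-3-methylbenzaldehyde
Conditions: MeI (1.0 equiv), K2CO3 (1.0 equiv), acetone, 0 °C → rt
Reagents that add atoms: iodomethane, CI
Why: selective Williamson O-methylation; the C4 hydroxyl, para to the formyl group, is the most acidic and is not held in the O–H···O=CH chelate, so one equivalent of weak base and MeI should methylate it in preference to the two ortho hydroxyls.

Step 6
Reactants: 9 2,6-dihydroxy-4-methoxy-3-methylbenzaldehyde; 2 butanoyl chloride
Product: 10 3-butanoyl-2,6-dihydroxy-4-methoxy-5-methylbenzaldehyde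
Conditions: AlCl3 (4 equiv), CH2Cl2–PhNO2, 0 °C → rt; aq. HCl
Reagents that add atoms: butanoyl chloride, CCCC(Cl)=O
Why: Friedel–Crafts acylation at the single remaining ring carbon, still activated by two ortho oxygens and one para oxygen; the neighbouring free hydroxyl takes up aluminium in the product chelate, which should shield the adjacent methyl ether from Lewis-acid cleavage.

Step 7
Reactants: 10 3-butanoyl-2,6-dihydroxy-4-methoxy-5-methylbenzaldehyde; 4 chloromethyl methyl ether
Product: 11 3-butanoyl-4-methoxy-2,6-bis(methoxymethoxy)-5-methylbenzaldehyde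
Conditions: NaH (3 equiv), MOMCl (3 equiv), DMF, 0 °C → rt
Reagents that add atoms: chloromethyl methyl ether, COCCl
Why: Williamson-type O-alkylation of the two chelated phenoxides; the ring has no free carbon left, so O-alkylation is the only productive course.

Step 8
Reactants: 11 3-butanoyl-4-methoxy-2,6-bis(methoxymethoxy)-5-methylbenzaldehyde
Product: 12 1-[3-(hydroxymethyl)-6-methoxy-2,4-bis(methoxymethoxy)-5-methylphenyl]butan-1-one
Conditions: NaBH4 (1.0 equiv), THF–MeOH, −20 → 0 °C
Reagents that add atoms: none
Why: chemoselective borohydride reduction; the aldehyde is far more electrophilic than the twisted, di-ortho-substituted aryl propyl ketone, so at low temperature only the formyl group should be reduced.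

Step 9
Reactants: 12 1-[3-(hydroxymethyl)-6-methoxy-2,4-bis(methoxymethoxy)-5-methylphenyl]butan-1-one
Product: 14 1-[3-(chloromethyl)-6-methoxy-2,4-bis(methoxymethoxy)-5-methylphenyl]butan-1-one, via benzylic mesylate 13 (not isolated)
Conditions: MsCl (1.2 equiv), Et3N (1.5 equiv), LiCl (3 equiv), THF, 0 °C → rt; used crude
Reagents that add atoms: lithium chloride, [Li+].[Cl-]; methanesulfonyl chloride, CS(Cl)(=O)=O (atoms in 13 only)
Why: sulfonylation followed by nucleophilic substitution by chloride; the oxygen-rich benzylic mesylate is displaced quickly under non-acidic conditions that keep the MOM acetals.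

Step 10
Reactants: 14 1-[3-(chloromethyl)-6-methoxy-2,4-bis(methoxymethoxy)-5-methylphenyl]butan-1-one
Product: 15 {[3-butanoyl-4-methoxy-2,6-bis(methoxymethoxy)-5-methylphenyl]methyl}zinc chloride (titrated THF solution, LiCl complex)
Conditions: Zn dust (2 equiv, activated with BrCH2CH2Br and Me3SiCl), LiCl (1.5 equiv), THF, 25 °C
Reagents that add atoms: zinc, [Zn]
Why: LiCl-mediated direct insertion of zinc into the benzylic C–Cl bond; the mild conditions tolerate the hindered ketone and the acetals, and LiCl clears the organozinc from the metal surface so that Wurtz coupling stays low.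

Step 11
Reactants: 6 1-[3-bromo-2,4,6-tris(methoxymethoxy)-5-methylphenyl]butan-1-one; 15 {[3-butanoyl-4-methoxy-2,6-bis(methoxymethoxy)-5-methylphenyl]methyl}zinc chloride
Product: 16 1-[3-{[3-butanoyl-4-methoxy-2,6-bis(methoxymethoxy)-5-methylphenyl]methyl}-2,4,6-tris(methoxymethoxy)-5-methylphenyl]butan-1-one
Conditions: Pd(OAc)2 (2 mol %), SPhos (2-dicyclohexylphosphino-2',6'-dimethoxybiphenyl, 4 mol %), THF, 25 → 50 °C; 15 (1.3 equiv) added over 2 h
Reagents that add atoms: none
Why: Pd(OAc)2 is reduced by the organozinc to a zerovalent palladium–SPhos complex, which inserts into the C–Br bond of 6; the benzyl group of 15 is then transferred from zinc to divalent palladium and reductive elimination forms the aryl–CH2 bond. The closest known reaction type is the Negishi coupling of benzylzinc halides with hindered, electron-rich aryl bromides under palladium/dialkylbiaryl phosphine catalysis. No ring is closed and no stereocentre is created. Site selectivity is fixed by the positions of bromine and zinc, so the step needs only chemoselectivity for cross-coupling over benzyl homocoupling and reduction of the bromide, which slow addition of 15 and the bulky electron-rich ligand should secure. The benzylzinc has no β-hydrogen and is too weak a nucleophile to attack the two twisted, di-ortho-substituted aryl ketones or the MOM acetals.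

Step 12
Reactants: 16 1-[3-{[3-butanoyl-4-methoxy-2,6-bis(methoxymethoxy)-5-methylphenyl]methyl}-2,4,6-tris(methoxymethoxy)-5-methylphenyl]butan-1-one
Product: 17 1-[3-{[3-butanoyl-2,6-dihydroxy-4-methoxy-5-methylphenyl]methyl}-2,4,6-trihydroxy-5-methylphenyl]butan-1-one (target)
Conditions: HCl (3 M in MeOH), 40 °C
Reagents that add atoms: none
Why: acid-catalysed acetal exchange (methanolysis) removes the five MOM ethers, while the aryl methyl ether, the ketones and the diarylmethane bridge should be stable to dilute HCl in methanol at this temperature.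

**Compound list**

1 | 2,4,6-trihydroxytoluene | Cc1c(O)cc(O)cc1O | starting material
2 | butanoyl chloride | CCCC(Cl)=O | starting material
3 | 1-(2,4,6-trihydroxy-3-methylphenyl)butan-1-one | CCCC(=O)c1c(O)cc(O)c(C)c1O | intermediate
4 | chloromethyl methyl ether | COCCl | starting material
5 | 1-[2,4,6-tris(methoxymethoxy)-3-methylphenyl]butan-1-one | CCCC(=O)c1c(OCOC)cc(OCOC)c(C)c1OCOC | intermediate
6 | 1-[3-bromo-2,4,6-tris(methoxymethoxy)-5-methylphenyl]butan-1-one | CCCC(=O)c1c(OCOC)c(C)c(OCOC)c(Br)c1OCOC | intermediate
7 | N-methyl-N-[(2,4,6-trihydroxy-3-methylphenyl)methylidene]methanaminium chloride | C[N+](C)=Cc1c(O)cc(O)c(C)c1O.[Cl-] | intermediate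
8 | 2,4,6-trihydroxy-3-methylbenzaldehyde | Cc1c(O)cc(O)c(C=O)c1O | intermediate
9 | 2,6-dihydroxy-4-methoxy-3-methylbenzaldehyde | COc1cc(O)c(C=O)c(O)c1C | intermediate
10 | 3-butanoyl-2,6-dihydroxy-4-methoxy-5-methylbenzaldehyde | CCCC(=O)c1c(OC)c(C)c(O)c(C=O)c1O | intermediate
11 | 3-butanoyl-4-methoxy-2,6-bis(methoxymethoxy)-5-methylbenzaldehyde | CCCC(=O)c1c(OC)c(C)c(OCOC)c(C=O)c1OCOC | intermediate
12 | 1-[3-(hydroxymethyl)-6-methoxy-2,4-bis(methoxymethoxy)-5-methylphenyl]butan-1-one | CCCC(=O)c1c(OC)c(C)c(OCOC)c(CO)c1OCOC | intermediate
13 | [3-butanoyl-4-methoxy-2,6-bis(methoxymethoxy)-5-methylphenyl]methyl methanesulfonate | CCCC(=O)c1c(OC)c(C)c(OCOC)c(COS(C)(=O)=O)c1OCOC | intermediate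
14 | 1-[3-(chloromethyl)-6-methoxy-2,4-bis(methoxymethoxy)-5-methylphenyl]butan-1-one | CCCC(=O)c1c(OC)c(C)c(OCOC)c(CCl)c1OCOC | intermediate
15 | {[3-butanoyl-4-methoxy-2,6-bis(methoxymethoxy)-5-methylphenyl]methyl}zinc chloride | CCCC(=O)c1c(OC)c(C)c(OCOC)c(C[Zn]Cl)c1OCOC | intermediate
16 | 1-[3-{[3-butanoyl-4-methoxy-2,6-bis(methoxymethoxy)-5-methylphenyl]methyl}-2,4,6-tris(methoxymethoxy)-5-methylphenyl]butan-1-one | CCCC(=O)c1c(OCOC)c(C)c(OCOC)c(Cc2c(OCOC)c(C)c(OC)c(C(=O)CCC)c2OCOC)c1OCOC | intermediate
17 | 1-[3-{[3-butanoyl-2,6-dihydroxy-4-methoxy-5-methylphenyl]methyl}-2,4,6-trihydroxy-5-methylphenyl]butan-1-one | CCCC(=O)c1c(O)c(C)c(O)c(Cc2c(O)c(C)c(OC)c(C(=O)CCC)c2O)c1O | target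

**Step count**
Total: 12 steps. Longest linear sequence: 9 steps (steps 4 to 12, from compound 1).

**Steps most likely to fail**

Step 11. Oxidative addition into the electron-rich C–Br bond flanked by two alkoxy groups may be slow, so that homocoupling of the benzylzinc and reduction of the bromide outrun cross-coupling. The fallback inverts the polarity and lets ring A act as the nucleophile. It sets out from 12 and 3 (3 in excess), heated with HCl in MeOH–dioxane. The two MOM groups of 12 should be lost to give 1-[2,4-dihydroxy-3-(hydroxymethyl)-6-methoxy-5-methylphenyl]butan-1-one F1 in the flask. F1 ionises to an ortho-quinone methide, which the free C5 of 3 traps in a Friedel–Crafts alkylation. The fallback rejoins the route at 17.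

Step 6. The AlCl3-complexed formyl group may deactivate the ring so far that acylation stalls, while the Lewis acid cleaves the methyl ether or removes the formyl group. The fallback introduces the ketone by directed ortho-metalation instead of electrophilic substitution. It sets out from 9:
- NaH and MOMCl in DMF should give 4-methoxy-2,6-bis(methoxymethoxy)-3-methylbenzaldehyde F2.
- NaBH4 in MeOH should give [4-methoxy-2,6-bis(methoxymethoxy)-3-methylphenyl]methanol F3.
- n-BuLi (2.2 equiv, TMEDA, THF, 0 °C) should form the alkoxide and then lithiate the ring CH flanked by OMe and OMOM, giving lithium [3-lithio-4-methoxy-2,6-bis(methoxymethoxy)-5-methylphenyl]methanolate F4.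
- N-methoxy-N-methylbutanamide, then aqueous NH4Cl, should convert F4 into the ketone.

The fallback rejoins the route at 12.

Step 5. Discrimination between the para hydroxyl and the two ortho hydroxyls may be incomplete, which would lead to over-methylation. The fallback replaces selective alkylation by exhaustive methylation and chelation-controlled dealkylation. It sets out from 8: excess MeI and K2CO3 in DMF should give 2,4,6-trimethoxy-3-methylbenzaldehyde F5. Excess AlCl3 in warm CH2Cl2 should then cleave only the two methyl ethers ortho to the formyl group, through the carbonyl–aluminium chelate. The fallback rejoins the route at 9.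

**Further compounds**
F1 | step 11 | 1-[2,4-dihydroxy-3-(hydroxymethyl)-6-methoxy-5-methylphenyl]butan-1-one | CCCC(=O)c1c(OC)c(C)c(O)c(CO)c1O
F2 | step 6 | 4-methoxy-2,6-bis(methoxymethoxy)-3-methylbenzaldehyde | COCOc1cc(OC)c(C)c(OCOC)c1C=O
F3 | step 6 | [4-methoxy-2,6-bis(methoxymethoxy)-3-methylphenyl]methanol | COCOc1cc(OC)c(C)c(OCOC)c1CO
F4 | step 6 | lithium [3-lithio-4-methoxy-2,6-bis(methoxymethoxy)-5-methylphenyl]methanolate | [Li]OCc1c(OCOC)c([Li])c(OC)c(C)c1OCOC
F5 | step 5 | 2,4,6-trimethoxy-3-methylbenzaldehyde | COc1cc(OC)c(C=O)c(OC)c1C
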